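**Strategy.** The ten-membered carbocycle is closed last at the C9–C10 bond (germacrane locants). C8(OH)–C9H2–C10(Me)=C1H is a homoallylic alcohol with an E-trisubstituted alkene, the signature of a nickel-catalysed reductive alkyne–epoxide coupling. The precursor is an acyclic cis-γ-lactone carrying a terminal C8–C9 epoxide on C7 and, on C6, a Z-alkenyl chain ending in a methyl alkyne (C1≡C10). One operation should close the cyclodecadiene, set the E geometry of C1=C10 by syn addition and release the C8 hydroxyl with the epoxide's configuration. C7 and C8 come from diethyl (R)-malate, C6 from a Felkin–Anh reduction and C11 from lactone methylation.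

Key step: step 13

Remark (locants and stereochemistry): germacrane locants are used throughout (C1–C10 carbocycle; C11, C12, C13 lactone α-carbon, carbonyl and methyl; C14 methyl on C10; C15 hydroxymethyl carbon on C4). The target is read as 6R,7S,8S,11R, i.e. a cis-fused 6,12-lactone (H6 and H7 on the same face) with the C11 methyl trans to C8.

**Route**

Step 1
Reactants: 1 prop-2-yn-1-ol; 2 5-bromopent-2-yne
Product: 5 (2Z)-3-iodo-2-(pent-3-yn-1-yl)prop-2-en-1-ol, via pent-3-yn-1-ylmagnesium bromide 3 (not isolated), via alkenylmagnesium alkoxide chelate 4 (not isolated)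
Conditions: 2, Mg, THF, 23 °C; then 1, CuI (10 mol%), Et2O–THF, 0→23 °C; then I2, −20→0 °C
Reagents that add atoms: iodine (II)
Why: Copper-catalysed anti-carbomagnesiation of the magnesium propargyl alkoxide should place the pentynyl group on the internal alkyne carbon and magnesium on the terminal carbon inside a five-membered alkoxide chelate, so that iodinolysis with retention gives the iodoalkene with iodine cis to CH2OH (the later C4=C5 geometry).

Step 2
Reactants: 5 (2Z)-3-iodo-2-(pent-3-yn-1-yl)prop-2-en-1-ol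
Product: 6 TBDPS ether of 5
Conditions: TBDPSCl, imidazole, CH2Cl2, 23 °C
Reagents that add atoms: tert-butyl(chloro)diphenylsilane (CC(C)(C)[Si](Cl)(c1ccccc1)c1ccccc1)
Why: Silyl ether formation at the primary allylic hydroxyl; the bulky TBDPS group should resist both 1,4 O-to-C silyl migration in the alkenyllithium of step 7 and the acid of step 10.

Step 3
Reactants: 7 diethyl (R)-malate; 8 tert-butyl bromoacetate
Product: 10 3-tert-butyl 1,2-diethyl (1R,2S)-1-hydroxypropane-1,2,3-tricarboxylate, via dilithium alkoxide enolate 9 (not isolated)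
Conditions: LiN(iPr)2 (2.2 equiv), THF, −78→−20 °C; then 8, −78→−10 °C
Reagents that add atoms: none
Why: Fráter–Seebach alkylation: the chelated dilithium alkoxide enolate is alkylated on the face anti to the alkoxide, which should set C7 (2S in 10) anti to the malate-derived C8 hydroxyl (1R in 10).

Step 4
Reactants: 10 hydroxy triester
Product: 11 4-tert-butyl 1-ethyl (2S)-2-[(1R)-1,2-dihydroxyethyl]butanedioate
Conditions: BH3·SMe2 (1.05 equiv), NaBH4 (5 mol%), THF, 0→23 °C; then MeOH
Reagents that add atoms: none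
Why: Hydroxyl-directed chemoselective ester reduction: the alkoxyborane formed at the C8 hydroxyl delivers hydride (NaBH4 as activator) only to the adjacent α-hydroxy ester, so C9 becomes CH2OH while the C6 ethyl ester and the C12 tert-butyl ester stay.

Step 5
Reactants: 11 diol diester
Product: 12 4-tert-butyl 1-ethyl (2S)-2-[(4R)-2,2-dimethyl-1,3-dioxolan-4-yl]butanedioate
Conditions: Me2C(OMe)2, PPTS (cat.), acetone, 23 °C
Reagents that add atoms: 2,2-dimethoxypropane (COC(C)(C)OC)
Why: Acetonide formation by transketalisation ties up the 1,2-diol before it can lactonise onto the ethyl ester and makes the C8 branch the large group for step 8.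

Step 6
Reactants: 12 acetonide diester
Product: 13 tert-butyl (3S)-3-[(4R)-2,2-dimethyl-1,3-dioxolan-4-yl]-4-[methoxy(methyl)amino]-4-oxobutanoate
Conditions: MeNH(OMe)·HCl, i-PrMgCl, THF, −20→0 °C
Reagents that add atoms: N,O-dimethylhydroxylamine hydrochloride (CNOC.Cl)
Why: Weinreb amide formation by aminolysis with the chloromagnesium amide made in the flask; the ethyl ester should react while the hindered tert-butyl ester and the acetonide stay.

Step 7
Reactants: 6 (Z)-alkenyl iodide; 13 Weinreb amide
Product: 15 (Z)-enone acetonide tert-butyl ester, via alkenyllithium 14 (not isolated)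
Conditions: 6, t-BuLi (2.05 equiv), Et2O, −78 °C; then 13, THF, −78→−40 °C; aq. NH4Cl
Reagents that add atoms: none
Why: Iodine–lithium exchange with retention of the Z geometry followed by Weinreb ketone synthesis: the chelated tetrahedral adduct should stop at the ketone stage and the tert-butyl ester is not attacked at −78 °C.

Step 8
Reactants: 15 (Z)-enone
Product: 17 cis-lactone acetonide, via potassium C6 alkoxide 16 (not isolated)
Conditions: K[(s-Bu)3BH], THF, −78 °C, then to 23 °C; aq. NH4Cl
Reagents that add atoms: none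
Why: Felkin–Anh 1,2-reduction: the bulky, non-chelating hydride should attack anti to the dioxolanyl group on C7 and so give the 6R alkoxide (O6 anti to the C11 branch), which closes on the tert-butyl ester on warming (5-exo-trig lactonisation) to the cis-4,5-disubstituted γ-lactone.

Step 9
Reactants: 17 cis-lactone acetonide
Product: 19 C11-methyl lactone acetonide, via lithium lactone enolate 18 (not isolated)
Conditions: LiN(iPr)2 (1.1 equiv), THF, −78 °C; then MeI, −78→−40 °C
Reagents that add atoms: iodomethane (CI)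
Why: Lactone enolate alkylation: methyl iodide should enter from the face opposite the cis C6 and C7 substituents, setting C11 (R) with the methyl trans to the C7 side chain.

Step 10
Reactants: 19 C11-methyl lactone acetonide
Product: 20 C8,C9-diol lactone
Conditions: AcOH–THF–H2O (3:1:1), 40 °C
Reagents that add atoms: none
Why: Acid hydrolysis of the terminal acetonide (acetal hydrolysis); the TBDPS ether, the lactone and the alkyne should stay untouched and no stereocentre is affected.

Step 11
Reactants: 20 C8,C9-diol lactone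
Product: 21 C9-iodo C8-hydroxy lactone
Conditions: PPh3, I2, imidazole, CH2Cl2, 0 °C
Reagents that add atoms: iodine (II)
Why: Appel-type iodination (oxyphosphonium formation and SN2 displacement by iodide) should occur only at the unhindered primary C9 hydroxyl, leaving the C8 hydroxyl and its configuration in place.

Step 12
Reactants: 21 C9-iodo C8-hydroxy lactone
Product: 22 epoxy alkynyl lactone
Conditions: Ag2O, THF, 4 Å molecular sieves, 23→40 °C, dark
Reagents that add atoms: none
Why: Silver-assisted intramolecular Williamson etherification of the iodohydrin: the C8 hydroxyl displaces iodide at C9 without a free alkoxide, so C8 keeps its configuration and the neighbouring lactone is not attacked.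

Step 13
Reactants: 22 epoxy alkynyl lactone
Product: 24 macrocyclic C8 alcohol (C15 TBDPS ether), via diethylborinate ester 23 (not isolated)
Conditions: Ni(cod)2 (30 mol%), PBu3 (60 mol%), Et3B (5 equiv), Et2O–THF, 23 °C, slow addition of 22 (final 0.003 M); aq. NaHCO3
Reagents that add atoms: none
Why: Proposed new method: the nickel-catalysed reductive coupling of an alkyne with a terminal epoxide, known between separate partners and for five- and six-membered ring closure with an exocyclic alkene, is extended to a ten-membered ring closure in which both alkyne carbons become ring atoms; zerovalent nickel bound to the C1≡C10 alkyne and the Et3B-activated epoxide should couple oxidatively at the unhindered C9 to an alkenylnickel alkoxide with nickel on C1, Et3B then passes ethyl to nickel and takes the alkoxide as the borinate, and β-hydride elimination followed by C–H reductive elimination puts hydrogen on C1 and returns zerovalent nickel. The carbocycle closes in the endo mode with respect to both partners (C8 and C9 of the epoxide and C10 and C1 of the alkyne all become ring atoms), giving the ten-membered 1(10),4-diene. No stereocentre is formed: C8 keeps the epoxide configuration because only the C9–O bond breaks, and the E geometry of C1=C10 follows from syn addition of C9 and H across the alkyne. The step needs regioselection for C10 over C1 and for C9 over C8; the second is steric, and the first is expected because bonding through C1 would give a more strained nine-membered ring with an exocyclic ethylidene and because methyl is the smaller alkyne substituent beside the new bond. It also needs ring closure to outrun oligomerisation and insertion of nickel into the allylic C6–O bond, which slow addition at high dilution and the hindered trisubstituted C4=C5 alkene should secure.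

Step 14
Reactants: 25 ethyl 2-(hydroxymethyl)prop-2-enoate
Product: 26 ethyl 2-({[tert-butyl(dimethyl)silyl]oxy}methyl)prop-2-enoate
Conditions: TBSCl, imidazole, CH2Cl2, 0→23 °C
Reagents that add atoms: tert-butyl(chloro)dimethylsilane (CC(C)(C)[Si](C)(C)Cl)
Why: Silyl ether formation masks the primary hydroxyl of the acrylate so that it cannot compete in the later esterification.

Step 15
Reactants: 26 silylated ethyl acrylate
Product: 27 2-({[tert-butyl(dimethyl)silyl]oxy}methyl)prop-2-enoic acid
Conditions: LiOH·H2O, THF–H2O (3:1), 0 °C; then 1 M HCl to pH 3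
Reagents that add atoms: lithium hydroxide ([Li+].[OH-])
Why: Ester saponification at 0 °C should cleave the ethyl ester without touching the silyl ether or adding to the α-substituted acrylate.

Step 16
Reactants: 24 macrocyclic C8 alcohol; 27 silylated acrylic acid
Product: 28 bis-silylated C8 ester
Conditions: EDC·HCl, DMAP, CH2Cl2, 0→23 °C
Reagents that add atoms: none
Why: Steglich esterification: the O-acylisourea from 27 is passed through the acylpyridinium ion to the secondary C8 hydroxyl, the only free hydroxyl in 24, with retention at C8.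

Step 17
Reactants: 28 bis-silylated C8 ester
Product: 29 target (CNP0167163.2)
Conditions: HF·pyridine, pyridine, THF, 0→23 °C
Reagents that add atoms: none
Why: Fluoride-mediated desilylation buffered with pyridine should remove both silyl ethers without acid-induced transannular cyclisation of the 1(10),4-diene or acyl migration.

**Compound list**

1 | prop-2-yn-1-ol | C#CCO | starting material
2 | 5-bromopent-2-yne | CC#CCCBr | starting material
3 | pent-3-yn-1-ylmagnesium bromide | CC#CCC[Mg]Br | intermediate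
4 | alkenylmagnesium alkoxide chelate (4-(pent-3-yn-1-yl)-2,5-dihydro-1,2-oxamagnesole) | CC#CCCC1=C[Mg]OC1 | intermediate
5 | (2Z)-3-iodo-2-(pent-3-yn-1-yl)prop-2-en-1-ol | OC/C(CCC#CC)=C\I | intermediate
6 | tert-butyl{[(2Z)-3-iodo-2-(pent-3-yn-1-yl)prop-2-en-1-yl]oxy}diphenylsilane | CC#CCC/C(CO[Si](c1ccccc1)(c1ccccc1)C(C)(C)C)=C/I | intermediate
7 | diethyl (2R)-2-hydroxybutanedioate (diethyl (R)-malate) | CCOC(=O)[C@H](O)CC(=O)OCC | starting material
8 | tert-butyl bromoacetate | BrCC(=O)OC(C)(C)C | starting material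
9 | dilithium alkoxide enolate of 7 | CCOC(=O)[C@H](O[Li])C=C(O[Li])OCC | intermediate
10 | 3-tert-butyl 1,2-diethyl (1R,2S)-1-hydroxypropane-1,2,3-tricarboxylate | CCOC(=O)[C@H](O)[C@H](CC(=O)OC(C)(C)C)C(=O)OCC | intermediate
11 | 4-tert-butyl 1-ethyl (2S)-2-[(1R)-1,2-dihydroxyethyl]butanedioate | OC[C@H](O)[C@H](CC(=O)OC(C)(C)C)C(=O)OCC | intermediate
12 | 4-tert-butyl 1-ethyl (2S)-2-[(4R)-2,2-dimethyl-1,3-dioxolan-4-yl]butanedioate | CC1(C)OC[C@H](O1)[C@H](CC(=O)OC(C)(C)C)C(=O)OCC | intermediate
13 | tert-butyl (3S)-3-[(4R)-2,2-dimethyl-1,3-dioxolan-4-yl]-4-[methoxy(methyl)amino]-4-oxobutanoate | CC1(C)OC[C@H](O1)[C@H](CC(=O)OC(C)(C)C)C(=O)N(C)OC | intermediate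
14 | (Z)-alkenyllithium from 6 | CC#CCC/C(CO[Si](c1ccccc1)(c1ccccc1)C(C)(C)C)=C/[Li] | intermediate
15 | tert-butyl (3S,5Z)-6-({[tert-butyl(diphenyl)silyl]oxy}methyl)-3-[(4R)-2,2-dimethyl-1,3-dioxolan-4-yl]-4-oxoundec-5-en-9-ynoate | CC#CCC/C(CO[Si](c1ccccc1)(c1ccccc1)C(C)(C)C)=C/C(=O)[C@@H](CC(=O)OC(C)(C)C)[C@@H]1COC(C)(C)O1 | intermediate
16 | potassium alkoxide of the 6R allylic alcohol from 15 (C12 tert-butyl ester) | CC#CCC/C(CO[Si](c1ccccc1)(c1ccccc1)C(C)(C)C)=C/[C@@H](O[K])[C@@H](CC(=O)OC(C)(C)C)[C@@H]1COC(C)(C)O1 | intermediate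
17 | (4R,5R)-5-[(1Z)-2-({[tert-butyl(diphenyl)silyl]oxy}methyl)hept-1-en-5-yn-1-yl]-4-[(4R)-2,2-dimethyl-1,3-dioxolan-4-yl]oxolan-2-one | CC#CCC/C(CO[Si](c1ccccc1)(c1ccccc1)C(C)(C)C)=C/[C@H]1OC(=O)C[C@H]1[C@@H]2COC(C)(C)O2 | intermediate
18 | lithium enolate of lactone 17 | CC#CCC/C(CO[Si](c1ccccc1)(c1ccccc1)C(C)(C)C)=C/[C@H]1OC(O[Li])=C[C@H]1[C@@H]2COC(C)(C)O2 | intermediate
19 | (3R,4R,5R)-5-[(1Z)-2-({[tert-butyl(diphenyl)silyl]oxy}methyl)hept-1-en-5-yn-1-yl]-4-[(4R)-2,2-dimethyl-1,3-dioxolan-4-yl]-3-methyloxolan-2-one | CC#CCC/C(CO[Si](c1ccccc1)(c1ccccc1)C(C)(C)C)=C/[C@H]1OC(=O)[C@H](C)[C@H]1[C@@H]2COC(C)(C)O2 | intermediate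
20 | (3R,4S,5R)-5-[(1Z)-2-({[tert-butyl(diphenyl)silyl]oxy}methyl)hept-1-en-5-yn-1-yl]-4-[(1R)-1,2-dihydroxyethyl]-3-methyloxolan-2-one | CC#CCC/C(CO[Si](c1ccccc1)(c1ccccc1)C(C)(C)C)=C/[C@H]1OC(=O)[C@H](C)[C@H]1[C@@H](O)CO | intermediate
21 | (3R,4S,5R)-5-[(1Z)-2-({[tert-butyl(diphenyl)silyl]oxy}methyl)hept-1-en-5-yn-1-yl]-4-[(1R)-1-hydroxy-2-iodoethyl]-3-methyloxolan-2-one | CC#CCC/C(CO[Si](c1ccccc1)(c1ccccc1)C(C)(C)C)=C/[C@H]1OC(=O)[C@H](C)[C@H]1[C@@H](O)CI | intermediate
22 | (3R,4R,5R)-5-[(1Z)-2-({[tert-butyl(diphenyl)silyl]oxy}methyl)hept-1-en-5-yn-1-yl]-3-methyl-4-[(2R)-oxiran-2-yl]oxolan-2-one | CC#CCC/C(CO[Si](c1ccccc1)(c1ccccc1)C(C)(C)C)=C/[C@H]1OC(=O)[C@H](C)[C@H]1[C@@H]2CO2 | intermediate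
23 | O-diethylboryl (borinate) derivative of 24 | CCB(CC)O[C@H]1C/C(C)=C/CC/C(CO[Si](c2ccccc2)(c2ccccc2)C(C)(C)C)=C/[C@H]2OC(=O)[C@H](C)[C@@H]12 | intermediate
24 | (3R,3aS,4S,6E,10Z,11aR)-10-({[tert-butyl(diphenyl)silyl]oxy}methyl)-4-hydroxy-3,6-dimethyl-3a,4,5,8,9,11a-hexahydrocyclodeca[b]furan-2(3H)-one | O[C@H]1C/C(C)=C/CC/C(CO[Si](c2ccccc2)(c2ccccc2)C(C)(C)C)=C/[C@H]2OC(=O)[C@H](C)[C@@H]12 | intermediate
25 | ethyl 2-(hydroxymethyl)prop-2-enoate | C=C(CO)C(=O)OCC | starting material
26 | ethyl 2-({[tert-butyl(dimethyl)silyl]oxy}methyl)prop-2-enoate | C=C(CO[Si](C)(C)C(C)(C)C)C(=O)OCC | intermediate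
27 | 2-({[tert-butyl(dimethyl)silyl]oxy}methyl)prop-2-enoic acid | C=C(CO[Si](C)(C)C(C)(C)C)C(=O)O | intermediate
28 | (3R,3aS,4S,6E,10Z,11aR)-10-({[tert-butyl(diphenyl)silyl]oxy}methyl)-3,6-dimethyl-2-oxo-2,3,3a,4,5,8,9,11a-octahydrocyclodeca[b]furan-4-yl 2-({[tert-butyl(dimethyl)silyl]oxy}methyl)prop-2-enoate | C=C(CO[Si](C)(C)C(C)(C)C)C(=O)O[C@H]1C/C(C)=C/CC/C(CO[Si](c2ccccc2)(c2ccccc2)C(C)(C)C)=C/[C@H]2OC(=O)[C@H](C)[C@@H]12 | intermediate
29 | (3R,3aS,4S,6E,10Z,11aR)-10-(hydroxymethyl)-3,6-dimethyl-2-oxo-2,3,3a,4,5,8,9,11a-octahydrocyclodeca[b]furan-4-yl 2-(hydroxymethyl)prop-2-enoate | C=C(CO)C(=O)O[C@H]1C/C(C)=C/CC/C(CO)=C/[C@H]2OC(=O)[C@H](C)[C@@H]12 | target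

**Step count and risks**

Total step count: 17 steps. Longest linear sequence: 13 steps (7 to 29 through steps 3–13, 16 and 17).

Steps most likely to fail:

1. Step 13 (labelled key step). What may go wrong: intermolecular coupling to oligomers, bond formation through C1 instead of C10, no turnover with an unactivated dialkyl alkyne at high dilution, or insertion of zerovalent nickel into the allylic C6–O bond. The fallback sets out from 19. Hydrozirconation with Cp2Zr(H)Cl (THF, slight excess so that zirconium settles on the methyl-bearing carbon) and iodinolysis with I2 should give the (E)-alkenyl iodide F1. AcOH–THF–H2O then gives the diol F2, and PPh3/I2/imidazole gives the iodohydrin F3. A nickel-catalysed reductive cross-electrophile coupling of the alkenyl iodide with the primary alkyl iodide (NiBr2(dme), 4,4'-di-tert-butyl-2,2'-bipyridine, Mn powder, NaI, DMA, slow addition) should close the same C9–C10 bond with retention of the E geometry. It comes back to the route at 24.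

2. Step 8. What may go wrong: poor facial selectivity if a transition state chelated through the acetonide oxygen competes with the Felkin–Anh one, or incomplete lactonisation onto the tert-butyl ester. The fallback sets out from 12. Reduction with i-Bu2AlH (CH2Cl2, −78 °C) gives the aldehyde F4. Addition of the alkenyllithium 14 under non-chelating conditions, where Felkin–Anh and 1,3-anti induction reinforce each other, should give the 6S allylic alcohol F5 (cold quench, no lactonisation). Mitsunobu inversion (PPh3, DIAD, 4-nitrobenzoic acid) gives the 6R 4-nitrobenzoate F6. K2CO3 in MeOH cleaves the benzoate and the freed alkoxide lactonises onto the tert-butyl ester, which comes back to the route at 17.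

3. Step 11. What may go wrong: loss of site selectivity between the two hydroxyls, or deoxygenative elimination of the vicinal diol to the terminal alkene under phosphine/iodine conditions. The fallback sets out from 20. Tin-catalysed selective sulfonylation of the primary hydroxyl (TsCl, Bu2SnO (cat.), Et3N, CH2Cl2) gives the primary tosylate F7. Finkelstein exchange (NaI, acetone, 50 °C) then comes back to the route at 21.

**Further compounds**

F1 | step 13 | (3R,4R,5R)-5-[(1Z,5E)-2-({[tert-butyl(diphenyl)silyl]oxy}methyl)-6-iodohepta-1,5-dien-1-yl]-4-[(4R)-2,2-dimethyl-1,3-dioxolan-4-yl]-3-methyloxolan-2-one | I/C(C)=C/CC/C(CO[Si](c1ccccc1)(c1ccccc1)C(C)(C)C)=C/[C@H]1OC(=O)[C@H](C)[C@H]1[C@@H]2COC(C)(C)O2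
F2 | step 13 | (3R,4S,5R)-5-[(1Z,5E)-2-({[tert-butyl(diphenyl)silyl]oxy}methyl)-6-iodohepta-1,5-dien-1-yl]-4-[(1R)-1,2-dihydroxyethyl]-3-methyloxolan-2-one | I/C(C)=C/CC/C(CO[Si](c1ccccc1)(c1ccccc1)C(C)(C)C)=C/[C@H]1OC(=O)[C@H](C)[C@H]1[C@@H](O)CO
F3 | step 13 | (3R,4S,5R)-5-[(1Z,5E)-2-({[tert-butyl(diphenyl)silyl]oxy}methyl)-6-iodohepta-1,5-dien-1-yl]-4-[(1R)-1-hydroxy-2-iodoethyl]-3-methyloxolan-2-one | I/C(C)=C/CC/C(CO[Si](c1ccccc1)(c1ccccc1)C(C)(C)C)=C/[C@H]1OC(=O)[C@H](C)[C@H]1[C@@H](O)CI
F4 | step 8 | tert-butyl (3S)-3-[(4R)-2,2-dimethyl-1,3-dioxolan-4-yl]-4-oxobutanoate | CC1(C)OC[C@H](O1)[C@H](CC(=O)OC(C)(C)C)C=O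
F5 | step 8 | 6S allylic alcohol (C6 epimer of the alcohol of 16, C12 tert-butyl ester) | CC#CCC/C(CO[Si](c1ccccc1)(c1ccccc1)C(C)(C)C)=C/[C@H](O)[C@@H](CC(=O)OC(C)(C)C)[C@@H]1COC(C)(C)O1
F6 | step 8 | 6R 4-nitrobenzoate of the allylic alcohol (C12 tert-butyl ester) | CC#CCC/C(CO[Si](c1ccccc1)(c1ccccc1)C(C)(C)C)=C/[C@@H](OC(=O)c1ccc(cc1)[N+](=O)[O-])[C@@H](CC(=O)OC(C)(C)C)[C@@H]1COC(C)(C)O1
F7 | step 11 | C9 4-methylbenzenesulfonate of diol 20 | CC#CCC/C(CO[Si](c1ccccc1)(c1ccccc1)C(C)(C)C)=C/[C@H]1OC(=O)[C@H](C)[C@H]1[C@@H](O)COS(=O)(=O)c1ccc(C)cc1
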